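**Plan**

Numbering: C1 CMe2, C2 CHBr, C3 and C4 CH2, C5 C(CH3)–O, O6, C7 enol ether carbon, C8 (methylated) and C9 epoxide carbons, C10 CH2, C11 fusion CH, C12 =CHBr. Ring A is the cyclohexane C1–C5/C11, ring B the oxepane C5/O6/C7–C11, and β is the face that carries the C5 methyl.
Enabling feature: with O6 left out, C7, C8 (with its methyl), C9, C10, C11 and C5 are the six ring atoms of carvone, and C1 with its two methyls is the isopropenyl group. Only C2–C4, the C5 methyl and C12 have to be added, and ring A lacks just the bond C1–C2.
Cuts, in retrosynthetic order: the C12–Br bond cis to O6 (back to a gem-dibromide), both C12–Br bonds, C7=C12 (lactone), C5–O6 (ketone), C2–Br (axial alcohol), the epoxide C–O bonds (enone), C1–C2 (alkene plus aldehyde), then C5–C4 and C5–CH3 (enolate alkylations).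
Forward: the carbocyclic forerunner of ring B is bought as (R)-carvone. Ring A closes onto it in step 4 to a trans-decalin, ring B grows from six to seven atoms by oxygen insertion in step 9, and C12 comes last.
Stereochemistry: C11 comes from (R)-carvone. C5 is set by allylation anti to isopropenyl and kept by retention in the migration. C8/C9 come from α-face nucleophilic epoxidation, C2 from equatorial hydride delivery followed by SN2 inversion, and the E enol ether from selective hydrogenolysis of the bromine cis to O6.

Key step: step 4

Remark: in the target the C12 bromine is trans to O6 and cis to C8 (E). Bromination–dehydrobromination of an exocyclic enol ether is expected to place it cis to the ring oxygen, so the route passes through the gem-dibromide.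

Step 1
Reactants: 1 (R)-(−)-carvone; 2 iodomethane
Product: 4 6-methylcarvone (C6 epimer mixture), via lithium dienolate 3 (not isolated)
Conditions: LiN(i-Pr)2, THF, −78 °C; then MeI, −78 → 0 °C
Reagents that add atoms: iodomethane, CI
Why: Kinetic deprotonation at the α' carbon (later C5) gives the cross-conjugated enolate, and its SN2 methylation (enolate alkylation) brings in the C5 methyl; the new centre forms as an epimer mixture, which does not matter because it is made planar again in step 2.

Step 2
Reactants: 4 6-methylcarvone; 5 allyl bromide
Product: 7 (5S,6S)-6-allyl-6-methylcarvone, via lithium enolate 6 (not isolated)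
Conditions: LiN(i-Pr)2, THF, −78 → 0 °C; then DMPU, allyl bromide, −78 °C → rt
Reagents that add atoms: allyl bromide, C=CCBr
Why: Enolate alkylation in which the tetrasubstituted enolate is attacked on the face away from the neighbouring isopropenyl group, so the allyl chain (C4–C2) ends anti and the methyl syn to it, which fixes C5.

Step 3
Reactants: 7 (5S,6S)-6-allyl-6-methylcarvone
Product: 8 (5S,6S)-6-methyl-6-(3-oxopropyl)carvone
Conditions: PdCl2(PhCN)2 (12 mol %), CuCl2·2H2O (12 mol %), AgNO2 (6 mol %), O2 (1 atm), t-BuOH/MeNO2 15:1, rt
Reagents that add atoms: dioxygen, O=O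
Why: The nitrite-modified, aldehyde-selective Wacker-type oxidation is known for allyl groups on quaternary carbons beside a carbonyl group and oxidises the monosubstituted alkene at its terminal carbon, while the 1,1-disubstituted and enone alkenes do not enter divalent palladium oxypalladation and no stereocentre is touched.

Step 4
Reactants: 8 (5S,6S)-6-methyl-6-(3-oxopropyl)carvone
Product: 10 trans-fused 2β-hydroxy decalin enone, via phenylsilyl ether 9 (not isolated)
Conditions: [N,N'-bis(3,5-di-tert-butylsalicylidene)-2,3-dimethylbutane-2,3-diaminato]cobalt (10 mol %), CrCl3(thf)3 (50 mol %), PhSiH3 (2 equiv), degassed THF (0.02 M), rt; then 1 M aq HCl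
Reagents that add atoms: none
Why: Proposed new method: a trivalent cobalt hydride, formed from the cobalt complex and PhSiH3, passes a hydrogen atom to the terminal CH2 of the isopropenyl group, which thereby becomes the second methyl on C1, and the tertiary C1 radical is caught by divalent chromium (kept available by electron exchange between divalent cobalt and trivalent chromium) as a tertiary alkylchromium that adds to the aldehyde carbon C2 in the manner of a Nozaki–Hiyama–Kishi reaction, the alkoxide being released as phenylsilyl ether 9. The closest known reaction type is the intermolecular, branch-selective coupling of 1,1-disubstituted alkenes with aldehydes under combined cobalt hydride and chromium catalysis; new here are the ring closure and the enone beside the reacting groups. Ring A closes in the 6-exo-trig mode onto the C=O bond through a chair in which the C5 methyl is axial and C7 and C10 are equatorial, so the anti relation of the two side chains set in step 2 can lead only to the trans fusion. C2 is the only new stereocentre: the bulky metal-bound oxygen is expected to take the pseudo-equatorial β position, but the route does not rely on this, because both epimers converge in step 6 and C2 is set again in steps 7 and 8. A C1 radical that adds directly to the carbonyl group is not lost, since divalent chromium should reduce the alkoxyl radical to the same chromium alkoxide before it can fragment. The step needs hydrogen atom transfer to the isopropenyl group alone, which is secured because this unhindered, electron-rich 1,1-disubstituted alkene accepts the hydrogen atom far better than the trisubstituted, electron-poor C8=C9 bond, and the three-atom tether lets closure outrun reduction of the radical.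

Step 5
Reactants: 10 trans-fused 2β-hydroxy decalin enone (with any 2α epimer)
Product: 11 8α,9α-epoxy hydroxy ketone
Conditions: 30% aq H2O2, NaOH (cat.), MeOH, 0 °C
Reagents that add atoms: hydrogen peroxide, OO
Why: Weitz–Scheffer epoxidation in which hydroperoxide adds axially to C9 on the α face, anti to the C11–C1 bond (the sense known for carvone) and anti to the axial C5 methyl, and the enolate closes the oxirane on the same face, which sets C8 and C9.

Step 6
Reactants: 11 8α,9α-epoxy hydroxy ketone
Product: 12 epoxy 2,7-diketone
Conditions: Dess–Martin periodinane, CH2Cl2, rt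
Reagents that add atoms: none
Why: The Dess–Martin oxidation works under near-neutral conditions, merges both C2 epimers into one ketone and leaves the epoxy ketone untouched.

Step 7
Reactants: 12 epoxy 2,7-diketone
Product: 13 2α (axial) alcohol
Conditions: LiBH(s-Bu)3 (1.1 equiv), THF, −78 °C
Reagents that add atoms: none
Why: In this bulky trialkylborohydride reduction the hydride reaches the C2 ketone along the equatorial trajectory, as with 4,4-dimethyl-3-keto terpenoids, to give the axial α alcohol, while C7 lies between two fully substituted carbons and is out of reach at low temperature.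

Step 8
Reactants: 13 2α (axial) alcohol
Product: 14 2β-bromo epoxy ketone
Conditions: CBr4, PPh3, toluene, 0 → 60 °C
Reagents that add atoms: tetrabromomethane, BrC(Br)(Br)Br
Why: In this Appel reaction the axial oxyphosphonium group is displaced by bromide in an SN2 process with inversion to the equatorial β bromide, a conversion known for axial neopentylic carbinols next to a gem-dimethyl group, and the electron-poor keto epoxide is not activated by the neutral reagent.

Step 9
Reactants: 14 2β-bromo epoxy ketone
Product: 15 bromo epoxy oxepan-7-one (ε-lactone)
Conditions: urea·H2O2, (CF3CO)2O, Na2HPO4, CH2Cl2, 0 °C → rt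
Reagents that add atoms: urea–hydrogen peroxide, NC(N)=O.OO (its oxygen is passed on through trifluoroperacetic acid, OOC(=O)C(F)(F)F)
Why: In this Baeyer–Villiger oxidation the tertiary alkyl carbon C5 of the Criegee adduct migrates in preference to the electron-poor oxirane carbon C8 with its high s character, and it does so with retention, so O6 enters between C5 and C7 and ring B becomes seven-membered, while the buffer protects the epoxide and the tertiary alkyl ester.

Step 10
Reactants: 15 bromo epoxy oxepan-7-one
Product: 16 7-methylene oxepane
Conditions: Cp2TiMe2 (3 equiv), toluene, 75 °C, dark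
Reagents that add atoms: dimethyltitanocene, C[Ti](C)(C1C=CC=C1)C1C=CC=C1
Why: In the Petasis methylenation the Cp2Ti=CH2 released on heating is small, non-basic and not Lewis acidic, so it should convert the crowded lactone carbonyl into the exocyclic enol ether C7=C12 and spare the epoxide and the alkyl bromide.

Step 11
Reactants: 16 7-methylene oxepane
Product: 18 (Z)-bromomethylene oxepane, via vicinal dibromide 17 (not isolated)
Conditions: Br2 (1.0 equiv), CH2Cl2, −78 °C; then DBU, −78 → 0 °C
Reagents that add atoms: bromine, BrBr
Why: In this bromination–dehydrobromination of an exocyclic enol ether, Br2 adds to the electron-rich C7=C12 bond and the base removes HBr from the α-bromo ether; by analogy with exocyclic glycals the bromine should end on the open side cis to O6, a geometry erased in step 12, and the equatorial C2 bromide has no antiperiplanar hydrogen and should survive the base.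

Step 12
Reactants: 18 (Z)-bromomethylene oxepane
Product: 20 dibromomethylene oxepane, via tribromide 19 (not isolated)
Conditions: Br2 (1.05 equiv), CH2Cl2, −40 → 0 °C; then DBU, 0 °C → rt
Reagents that add atoms: bromine, BrBr
Why: A second bromination–dehydrobromination is possible because the bromo enol ether is still nucleophilic enough to add Br2, and the acidified CHBr2 proton, the only β hydrogen of C7, is then removed to give the gem-dibromide.

Step 13
Reactants: 20 dibromomethylene oxepane
Product: 21 target CNP0375295.1
Conditions: Pd(PPh3)4 (5 mol %), Bu3SnH (1.05 equiv), BHT (cat.), toluene, rt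
Reagents that add atoms: none
Why: In the palladium-catalysed hydrogenolysis of a 1,1-dibromoalkene with Bu3SnH, zerovalent palladium inserts into the less hindered C–Br bond, here the one cis to O6 and trans to the quaternary C8, and hydride transfer and reductive elimination go with retention, so the remaining bromine is cis to C8 and trans to O6 (E); the neopentylic sp3 C2–Br bond does not undergo oxidative addition and BHT holds down tin radical chains.

**Compound list**

1 | (R)-(−)-carvone, (5R)-2-methyl-5-(prop-1-en-2-yl)cyclohex-2-en-1-one | CC(=C)[C@@H]1CC=C(C)C(=O)C1 | starting material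
2 | iodomethane | CI | starting material
3 | lithium cross-conjugated dienolate of 1 (not isolated) | [Li+].CC(=C)[C@@H]1CC=C(C)C([O-])=C1 | intermediate
4 | 6-methylcarvone, (5R)-2,6-dimethyl-5-(prop-1-en-2-yl)cyclohex-2-en-1-one, epimer mixture at C6 | CC(=C)[C@@H]1CC=C(C)C(=O)C1C | intermediate
5 | allyl bromide, 3-bromoprop-1-ene | C=CCBr | starting material
6 | lithium enolate of 4 (not isolated) | [Li+].CC(=C)[C@@H]1CC=C(C)C([O-])=C1C | intermediate
7 | (5S,6S)-2,6-dimethyl-5-(prop-1-en-2-yl)-6-(prop-2-en-1-yl)cyclohex-2-en-1-one; allyl anti, methyl syn to isopropenyl | CC(=C)[C@@H]1CC=C(C)C(=O)[C@@]1(C)CC=C | intermediate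
8 | 3-[(1S,6S)-1,3-dimethyl-2-oxo-6-(prop-1-en-2-yl)cyclohex-3-en-1-yl]propanal; oxopropyl anti to isopropenyl | CC(=C)[C@@H]1CC=C(C)C(=O)[C@@]1(C)CCC=O | intermediate
9 | O-phenylsilyl ether of 10 (not isolated) | CC1(C)[C@@H](O[SiH2]c3ccccc3)CC[C@]2(C)C(=O)C(C)=CC[C@@H]12 | intermediate
10 | (4aS,6S,8aS)-6-hydroxy-2,5,5,8a-tetramethyl-4a,5,6,7,8,8a-hexahydronaphthalen-1(4H)-one; trans-decalin, C7 ketone, C8=C9, 2β-OH equatorial, 5β-CH3, 11α-H (any 2α epimer is carried on to 12) | CC1(C)[C@@H](O)CC[C@]2(C)C(=O)C(C)=CC[C@@H]12 | intermediate
11 | 8α,9α-epoxide of 10; epoxide oxygen α, C8 methyl β, 2β-OH, C7 ketone | CC1(C)[C@@H](O)CC[C@]2(C)C(=O)[C@]3(C)O[C@@H]3C[C@@H]12 | intermediate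
12 | 8α,9α-epoxy trans-decalin-2,7-dione, 5β-CH3, 11α-H | CC1(C)C(=O)CC[C@]2(C)C(=O)[C@]3(C)O[C@@H]3C[C@@H]12 | intermediate
13 | 2α-hydroxy (axial) 8α,9α-epoxy trans-decalin-7-one | CC1(C)[C@H](O)CC[C@]2(C)C(=O)[C@]3(C)O[C@@H]3C[C@@H]12 | intermediate
14 | 2β-bromo (equatorial) 8α,9α-epoxy trans-decalin-7-one | CC1(C)[C@@H](Br)CC[C@]2(C)C(=O)[C@]3(C)O[C@@H]3C[C@@H]12 | intermediate
15 | 2β-bromo 8α,9α-epoxy ε-lactone; O6 between C5 and C7, rings A and B trans-fused | CC1(C)[C@@H](Br)CC[C@]2(C)OC(=O)[C@]3(C)O[C@@H]3C[C@@H]12 | intermediate
16 | 2β-bromo 8α,9α-epoxy 7-methylene oxepane (C7=C12H2) | CC1(C)[C@@H](Br)CC[C@]2(C)OC(=C)[C@]3(C)O[C@@H]3C[C@@H]12 | intermediate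
17 | 7-bromo-7-(bromomethyl) oxepane, C7 configuration open (not isolated) | CC1(C)[C@@H](Br)CC[C@]2(C)OC(Br)(CBr)[C@]3(C)O[C@@H]3C[C@@H]12 | intermediate
18 | (Z)-7-(bromomethylene) oxepane, C12 bromine cis to O6 | CC1(C)[C@@H](Br)CC[C@]2(C)O/C(=C\Br)[C@]3(C)O[C@@H]3C[C@@H]12 | intermediate
19 | 7-bromo-7-(dibromomethyl) oxepane, C7 configuration open (not isolated) | CC1(C)[C@@H](Br)CC[C@]2(C)OC(Br)(C(Br)Br)[C@]3(C)O[C@@H]3C[C@@H]12 | intermediate
20 | 7-(dibromomethylene) oxepane | CC1(C)[C@@H](Br)CC[C@]2(C)OC(=C(Br)Br)[C@]3(C)O[C@@H]3C[C@@H]12 | intermediate
21 | CNP0375295.1; (2S,5S,8R,9R,11S,7E) in the numbering used here: 2β-Br equatorial, 5β-CH3, 8α,9α-epoxide, 11α-H, C12 bromine trans to O6 | CC1(C)[C@@H](Br)CC[C@]2(C)O/C(=C/Br)[C@]3(C)O[C@@H]3C[C@@H]12 | target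

**Total step count:** 13. **Longest linear sequence:** 13 steps from 1.

**Three steps most likely to fail**

Step 4. The C1 radical may take up a second hydrogen atom and end as an isopropyl group. Hydrogen atom transfer may stray to the enone, the aldehyde may be hydrosilylated or pinacol-coupled, or the two metals may fail to turn each other over. The fallback uses known chemistry: chromium is given up, and the closure is run as an iron-hydride-initiated radical cyclisation of an alkene-tethered carbonyl compound. Setting out from 8, Fe(acac)3 and PhSiH3 in EtOH at 60 °C would generate the same C1 radical. It adds directly to the C=O bond in the 6-exo mode, and the alkoxyl radical is then reduced by divalent iron and protonated by the solvent. This comes back to the route at 10 and makes no compound outside the list (F0).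

Step 9. The peracid may fail to add to a carbonyl flanked by two fully substituted carbons. The oxirane carbon may migrate instead of C5, or acid may open the epoxide or ionise the tertiary ester. The fallback reverses the order of oxygen insertion and epoxidation, so that C5 competes only with an alkenyl carbon and the carbonyl has a flat neighbour.

- It sets out from 10. A peracid Baeyer–Villiger oxidation (m-CPBA, NaHCO3, CH2Cl2), of the kind known for cyclohexenones with a quaternary α' carbon, would give the unsaturated hydroxy lactone F1.
- Nucleophilic epoxidation with t-BuOOH and DBU on the α face would give the hydroxy epoxy lactone F2.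
- Dess–Martin oxidation would give the keto epoxy lactone F3, and LiBH(s-Bu)3 reduction the axial hydroxy epoxy lactone F4.
- Appel bromination of F4 comes back to the route at 15.

Step 13. Zerovalent palladium may ionise the allylic C8–O bond of the epoxide. Both vinylic bromines may be lost, insertion may not discriminate between them, or a tin radical chain may remove the C2 bromine. The fallback replaces catalytic hydrogenolysis by halogen–metal exchange. Setting out from 20, i-PrMgCl·LiCl in THF at −78 °C would exchange the exposed bromine cis to O6, where the ring oxygen can also hold the metal, to give the α-bromoalkenylmagnesium chloride F5. Protonation with MeOH at −78 °C with retention then arrives at 21.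

**Further compounds**

F0 | step 4 | none | none
F1 | step 9 | 2β-hydroxy α,β-unsaturated ε-lactone (O6 inserted, C8=C9 kept) | CC1(C)[C@@H](O)CC[C@]2(C)OC(=O)C(C)=CC[C@@H]12
F2 | step 9 | 2β-hydroxy 8α,9α-epoxy ε-lactone | CC1(C)[C@@H](O)CC[C@]2(C)OC(=O)[C@]3(C)O[C@@H]3C[C@@H]12
F3 | step 9 | 2-oxo 8α,9α-epoxy ε-lactone | CC1(C)C(=O)CC[C@]2(C)OC(=O)[C@]3(C)O[C@@H]3C[C@@H]12
F4 | step 9 | 2α-hydroxy (axial) 8α,9α-epoxy ε-lactone | CC1(C)[C@H](O)CC[C@]2(C)OC(=O)[C@]3(C)O[C@@H]3C[C@@H]12
F5 | step 13 | α-bromoalkenylmagnesium chloride, magnesium cis and bromine trans to O6 | CC1(C)[C@@H](Br)CC[C@]2(C)O/C(=C(/Br)[Mg]Cl)[C@]3(C)O[C@@H]3C[C@@H]12
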